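**Strategy.** Ring B, C5 and the gem-dimethyl carbon C4 are bought together as (R)-carvone, whose isopropenyl group is C4 with both of its methyls in disguise. Two enolate alkylations at C10 add the angular methyl and a 3-iodopropyl arm (C1–C3) anti to the isopropenyl group. The key step then closes ring A, the gem-dimethylcyclohexane, as the last ring: a Markovnikov hydrogen-atom-transfer hydroalkylation joins C3 to C4, turns =CH2 into the second methyl and gives the trans-decalin directly. A pre-formed (R)-butenolide is attached at the very end by cross-metathesis with a 2-methylene aldehyde, which also sets the (E)-enal.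

Key step: step 8

Remark: labdane-type numbering is used (C10 = methyl-bearing ring-fusion carbon, C5 = ring-fusion CH, C4 = gem-dimethyl carbon, C1–C3 = the CH2 groups of ring A, C8/C9 = the ring B alkene, C11–C16 = side chain out to the butenolide CH). Commercial supply of 1, 7, 9 and 14 is assumed.

**Butenolide branch**

Step 1
Reactants: 1 methyl (2R)-oxirane-2-carboxylate
Product: 2 methyl (2R)-2-hydroxypent-4-enoate
Conditions: CH2=CHMgBr, CuI (10 mol %), THF, −78 to −40 °C; aq NH4Cl
Reagents that add atoms: vinylmagnesium bromide, C=C[Mg]Br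
Why: Copper-catalysed Grignard opening of the terminal epoxide at its CH2 carbon (SN2), which at low temperature should outrun addition to the ester; the stereocentre is not touched and stays R.

Step 2
Reactants: 2 methyl (2R)-2-hydroxypent-4-enoate
Product: 3 methyl (2R)-2-(acetyloxy)pent-4-enoate
Conditions: Ac2O, pyridine, DMAP (cat.), CH2Cl2, 0 °C to rt
Reagents that add atoms: acetic anhydride, CC(=O)OC(C)=O
Why: DMAP-catalysed O-acylation of the secondary alcohol; no bond to the stereocentre is broken.

Step 3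
Reactants: 3 methyl (2R)-2-(acetyloxy)pent-4-enoate
Product: 4 (5R)-4-hydroxy-5-(prop-2-en-1-yl)furan-2(5H)-one
Conditions: LiN(SiMe3)2 (2.5 equiv), THF, −78 to 0 °C; 1 M HCl
Reagents that add atoms: none
Why: Dieckmann-type intramolecular Claisen condensation (5-exo-trig attack of the acetate enolate on the methyl ester), driven by deprotonation of the acidic tetronic acid; C5 should keep its configuration because the acetate CH3 is deprotonated faster than the hindered C2–H.

Step 4
Reactants: 4 (5R)-4-hydroxy-5-(prop-2-en-1-yl)furan-2(5H)-one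
Product: 5 (2R)-5-oxo-2-(prop-2-en-1-yl)-2,5-dihydrofuran-3-yl trifluoromethanesulfonate
Conditions: Tf2O, i-Pr2NEt, CH2Cl2, −78 °C
Reagents that add atoms: trifluoromethanesulfonic anhydride, O=S(=O)(OS(=O)(=O)C(F)(F)F)C(F)(F)F
Why: O-sulfonylation of the enolic hydroxyl gives the vinylogous acyl triflate; the low temperature should prevent epimerisation at C5.

Step 5
Reactants: 5 (2R)-5-oxo-2-(prop-2-en-1-yl)-2,5-dihydrofuran-3-yl trifluoromethanesulfonate
Product: 6 (5R)-4-(hydroxymethyl)-5-(prop-2-en-1-yl)furan-2(5H)-one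
Conditions: Bu3SnCH2OH, Pd(PPh3)4 (5 mol %), LiCl, 1,4-dioxane, 90 °C
Reagents that add atoms: (tributylstannyl)methanol, CCCC[Sn](CCCC)(CCCC)CO
Why: Stille coupling of the electron-poor vinyl triflate with the hydroxymethylstannane; the neutral conditions should leave the base-sensitive C5–H stereocentre alone.

**Decalin branch and endgame**

Step 6
Reactants: 7 (R)-carvone, (5R)-2-methyl-5-(prop-1-en-2-yl)cyclohex-2-en-1-one
Product: 8 (5R,6S)-2,6-dimethyl-5-(prop-1-en-2-yl)cyclohex-2-en-1-one (trans epimer expected as the major one; the C6 epimer is carried along)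
Conditions: LiN(i-Pr)2, THF, −78 °C; MeI, −78 to 0 °C
Reagents that add atoms: iodomethane, CI
Why: Kinetic deprotonation of the enone at the alpha-prime carbon and SN2 methylation; the new centre is erased by the next deprotonation, so its configuration is immaterial.

Step 7
Reactants: 8 (5R,6S)-2,6-dimethyl-5-(prop-1-en-2-yl)cyclohex-2-en-1-one; 9 1,3-diiodopropane
Product: 10 (5S,6S)-6-(3-iodopropyl)-2,6-dimethyl-5-(prop-1-en-2-yl)cyclohex-2-en-1-one (iodopropyl arm trans to the isopropenyl group)
Conditions: LiN(i-Pr)2, THF, −78 °C; DMPU, 9 (4 equiv), −78 to 0 °C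
Reagents that add atoms: none
Why: Enolate SN2 alkylation that creates the quaternary carbon C10; the electrophile should approach the enolate face anti to the adjacent isopropenyl group (1,2-substrate control), which places the arm trans and the methyl cis to it.

Step 8
Reactants: 10 (5S,6S)-6-(3-iodopropyl)-2,6-dimethyl-5-(prop-1-en-2-yl)cyclohex-2-en-1-one
Product: 11 (4aS,8aS)-2,5,5,8a-tetramethyl-4a,5,6,7,8,8a-hexahydronaphthalen-1(4H)-one
Conditions: Mn(dpm)3 (20 mol %), Ni(acac)2 (10 mol %), PhSiH3 (slow addition), K2CO3, (CF3)2CHOH, ClCH2CH2Cl/propylene carbonate, 0.01 M, rt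
Reagents that add atoms: none
Why: Proposed new method: a manganese hydride formed from Mn(dpm)3 and PhSiH3 should transfer a hydrogen atom to the CH2 terminus of the isopropenyl group (Markovnikov selectivity), which turns that carbon into the second methyl and leaves a tertiary radical at C4, while low-valent nickel activates the primary C3–I bond; capture of the C4 radical at nickel and C(sp3)–C(sp3) reductive elimination then forge the C3–C4 bond. The closest known reaction type is the intermolecular Mn/Ni dual-catalytic Markovnikov hydroalkylation of 1,1-disubstituted alkenes with primary alkyl iodides, which builds this kind of quaternary carbon but has not been shown in ring-closing mode or beside an enone. Ring A closes as a six-membered carbocycle in a formal 6-exo-tet sense, the breaking C3–I bond lying outside the new ring. No stereocentre is created, since C4 carries two methyl groups; the trans ring fusion follows from the anti, diequatorial disposition of the C10 arm and the C5 isopropenyl group fixed in step 7. The step needs hydrogen-atom transfer to the electron-rich 1,1-disubstituted alkene in preference to the electron-poor trisubstituted enone, and ring closure in preference to plain reduction of the radical or the iodide; the polarity difference of the two alkenes, slow addition of the silane, high dilution and the proximity enforced by the quaternary C10 should secure both.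

Step 9
Reactants: 11 (4aS,8aS)-2,5,5,8a-tetramethyl-4a,5,6,7,8,8a-hexahydronaphthalen-1(4H)-one
Product: 13 (4aS,8aS)-2,5,5,8a-tetramethyl-3,4,4a,5,6,7,8,8a-octahydronaphthalen-1-yl trifluoromethanesulfonate, via lithium enolate 12 (not isolated)
Conditions: LiBH(s-Bu)3, THF, −78 °C; PhNTf2, −78 °C to rt
Reagents that add atoms: N-phenylbis(trifluoromethanesulfonimide), O=S(=O)(N(c1ccccc1)S(=O)(=O)C(F)(F)F)C(F)(F)F
Why: Conjugate hydride reduction of the alpha-methyl enone by the bulky borohydride gives the C8–C9 enolate regiospecifically, and O-sulfonylation gives the tetrasubstituted vinyl triflate; 1,2-attack is blocked by the neopentyl carbonyl and no stereocentre is affected.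

Step 10
Reactants: 13 (4aS,8aS)-2,5,5,8a-tetramethyl-3,4,4a,5,6,7,8,8a-octahydronaphthalen-1-yl trifluoromethanesulfonate; 14 4,4-diethoxybut-1-ene
Product: 17 4-[(4aS,8aS)-2,5,5,8a-tetramethyl-3,4,4a,5,6,7,8,8a-octahydronaphthalen-1-yl]butanal, via alkylborane 15 (not isolated), via diethyl acetal 16 (not isolated)
Conditions: 14, 9-BBN, THF, 0 °C to rt; then 13, Pd(dppf)Cl2 (10 mol %), AsPh3, Cs2CO3, DMF/H2O, 60 °C; then 1 M HCl, THF, rt
Reagents that add atoms: water, O
Why: Anti-Markovnikov hydroboration of the terminal alkene, B-alkyl Suzuki–Miyaura coupling with the vinyl triflate (oxidative addition to zerovalent palladium, transmetalation of the primary alkyl group, reductive elimination) and acid hydrolysis of the acetal in the work-up; no stereocentre is involved.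

Step 11
Reactants: 17 4-[(4aS,8aS)-2,5,5,8a-tetramethyl-3,4,4a,5,6,7,8,8a-octahydronaphthalen-1-yl]butanal
Product: 18 2-methylidene-4-[(4aS,8aS)-2,5,5,8a-tetramethyl-3,4,4a,5,6,7,8,8a-octahydronaphthalen-1-yl]butanal
Conditions: aq CH2O (37 %), pyrrolidine (10 mol %), propionic acid (10 mol %), i-PrOH, 45 °C
Reagents that add atoms: formaldehyde, C=O
Why: Amine-catalysed Mannich condensation with formaldehyde followed by elimination of the amine (alpha-methylenation of an aldehyde that has an alpha-CH2 group).

Step 12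
Reactants: 18 2-methylidene-4-[(4aS,8aS)-2,5,5,8a-tetramethyl-3,4,4a,5,6,7,8,8a-octahydronaphthalen-1-yl]butanal; 6 (5R)-4-(hydroxymethyl)-5-(prop-2-en-1-yl)furan-2(5H)-one
Product: 19 (2E)-4-[(2R)-3-(hydroxymethyl)-5-oxo-2,5-dihydrofuran-2-yl]-2-{2-[(4aS,8aS)-2,5,5,8a-tetramethyl-3,4,4a,5,6,7,8,8a-octahydronaphthalen-1-yl]ethyl}but-2-enal (CNP0197865.2)
Conditions: 6 (2 equiv), second-generation Hoveyda–Grubbs catalyst (10 mol %), CH2Cl2, 40 °C
Reagents that add atoms: none
Why: Olefin cross-metathesis of a terminal alkene with a 2-substituted acrolein, which does not homodimerise; the trisubstituted enal should form as the thermodynamically preferred (E) isomer (CHO trans to C15), while the tetrasubstituted ring alkene and the butenolide alkene are inert.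

**Compound list**

1 | methyl (2R)-oxirane-2-carboxylate | COC(=O)[C@H]1CO1 | starting material
2 | methyl (2R)-2-hydroxypent-4-enoate | C=CC[C@H](C(=O)OC)O | intermediate
3 | methyl (2R)-2-(acetyloxy)pent-4-enoate | C=CC[C@H](C(=O)OC)OC(C)=O | intermediate
4 | (5R)-4-hydroxy-5-(prop-2-en-1-yl)furan-2(5H)-one | C=CC[C@H]1OC(=O)C=C1O | intermediate
5 | (2R)-5-oxo-2-(prop-2-en-1-yl)-2,5-dihydrofuran-3-yl trifluoromethanesulfonate | C=CC[C@H]1OC(=O)C=C1OS(=O)(=O)C(F)(F)F | intermediate
6 | (5R)-4-(hydroxymethyl)-5-(prop-2-en-1-yl)furan-2(5H)-one | C=CC[C@H]1OC(=O)C=C1CO | intermediate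
7 | (R)-carvone | CC1=CC[C@H](CC1=O)C(C)=C | starting material
8 | (5R,6S)-2,6-dimethyl-5-(prop-1-en-2-yl)cyclohex-2-en-1-one (major epimer) | CC1=CC[C@H]([C@H](C)C1=O)C(C)=C | intermediate
9 | 1,3-diiodopropane | ICCCI | starting material
10 | (5S,6S)-6-(3-iodopropyl)-2,6-dimethyl-5-(prop-1-en-2-yl)cyclohex-2-en-1-one | CC1=CC[C@H]([C@](C)(CCCI)C1=O)C(C)=C | intermediate
11 | (4aS,8aS)-2,5,5,8a-tetramethyl-4a,5,6,7,8,8a-hexahydronaphthalen-1(4H)-one | CC1=CC[C@H]2C(C)(C)CCC[C@]2(C)C1=O | intermediate
12 | lithium (4aS,8aS)-2,5,5,8a-tetramethyl-3,4,4a,5,6,7,8,8a-octahydronaphthalen-1-olate | CC1=C(O[Li])[C@@]2(C)CCCC(C)(C)[C@@H]2CC1 | intermediate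
13 | (4aS,8aS)-2,5,5,8a-tetramethyl-3,4,4a,5,6,7,8,8a-octahydronaphthalen-1-yl trifluoromethanesulfonate | CC1=C(OS(=O)(=O)C(F)(F)F)[C@@]2(C)CCCC(C)(C)[C@@H]2CC1 | intermediate
14 | 4,4-diethoxybut-1-ene | C=CCC(OCC)OCC | starting material
15 | 9-(4,4-diethoxybutyl)-9-borabicyclo[3.3.1]nonane | CCOC(CCCB1C2CCCC1CCC2)OCC | intermediate
16 | (4aS,8aS)-1-(4,4-diethoxybutyl)-2,5,5,8a-tetramethyl-3,4,4a,5,6,7,8,8a-octahydronaphthalene | CC1=C(CCCC(OCC)OCC)[C@@]2(C)CCCC(C)(C)[C@@H]2CC1 | intermediate
17 | 4-[(4aS,8aS)-2,5,5,8a-tetramethyl-3,4,4a,5,6,7,8,8a-octahydronaphthalen-1-yl]butanal | CC1=C(CCCC=O)[C@@]2(C)CCCC(C)(C)[C@@H]2CC1 | intermediate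
18 | 2-methylidene-4-[(4aS,8aS)-2,5,5,8a-tetramethyl-3,4,4a,5,6,7,8,8a-octahydronaphthalen-1-yl]butanal | CC1=C(CCC(=C)C=O)[C@@]2(C)CCCC(C)(C)[C@@H]2CC1 | intermediate
19 | (2E)-4-[(2R)-3-(hydroxymethyl)-5-oxo-2,5-dihydrofuran-2-yl]-2-{2-[(4aS,8aS)-2,5,5,8a-tetramethyl-3,4,4a,5,6,7,8,8a-octahydronaphthalen-1-yl]ethyl}but-2-enal | CC1=C(CC/C(C=O)=C\C[C@H]2OC(=O)C=C2CO)[C@@]2(C)CCCC(C)(C)[C@@H]2CC1 | target

**Totals and risks**

Total step count: 12. Longest linear sequence: 7 steps (steps 6–12 from 7); the butenolide branch is 5 steps (steps 1–5). The butenolide ring is closed in step 3 and ring A in step 8; no ring is formed afterwards.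

Steps most likely to fail:

1. Step 8 (Proposed new method). Process at risk: hydrogen-atom transfer followed by plain reduction of the C4 radical, reduction of the iodide, or hydrogen-atom transfer to the enone may outrun the nickel-mediated C–C coupling, so that the ring does not close. Fallback with known chemistry only, setting out from 8 and returning to 11:
   - Alkylation of the enolate of 8 (LiN(i-Pr)2, THF, −78 °C) with methyl 2-(bromomethyl)acrylate should give, with the same anti selectivity, methyl 2-{[(1S,6S)-1,3-dimethyl-2-oxo-6-(prop-1-en-2-yl)cyclohex-3-en-1-yl]methyl}prop-2-enoate F1.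
   - Fe(acac)3 and PhSiH3 in EtOH/ethylene glycol at 60 °C generate the same C4 radical, which adds to the unsubstituted acrylate terminus (intramolecular Giese reaction, 6-endo-trig). This gives methyl (4aS,8aS)-4,4,7,8a-tetramethyl-8-oxo-1,2,3,4,4a,5,8,8a-octahydronaphthalene-2-carboxylate F2, with ring A closed and an ester on C2.
   - Saponification (LiOH, THF/H2O) gives (4aS,8aS)-4,4,7,8a-tetramethyl-8-oxo-1,2,3,4,4a,5,8,8a-octahydronaphthalene-2-carboxylic acid F3.
   - Photocatalytic hydrodecarboxylation (acridinium photocatalyst, PhSSPh, 2,6-lutidine, CF3CH2OH, blue light) removes the carboxyl group and gives 11.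

2. Step 12. Process at risk: slow initiation and turnover at the electron-poor 1,1-disubstituted alkene of 18, with homodimerisation of 6 and double-bond migration in its allyl group by ruthenium hydrides competing. Fallback, setting out from 17 and 6 and returning to 19, replaces metathesis by a Wittig reaction of a formyl-stabilised ylide:
   - alpha-Bromination of 17 (N-bromosuccinimide, catalytic pyrrolidine, CH2Cl2, 0 °C) gives 2-bromo-4-[(4aS,8aS)-2,5,5,8a-tetramethyl-3,4,4a,5,6,7,8,8a-octahydronaphthalen-1-yl]butanal F4.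
   - PPh3 in toluene gives {1-oxo-4-[(4aS,8aS)-2,5,5,8a-tetramethyl-3,4,4a,5,6,7,8,8a-octahydronaphthalen-1-yl]butan-2-yl}triphenylphosphonium bromide F5.
   - Aqueous NaOH/CH2Cl2 gives 4-[(4aS,8aS)-2,5,5,8a-tetramethyl-3,4,4a,5,6,7,8,8a-octahydronaphthalen-1-yl]-2-(triphenylphosphoranylidene)butanal F6.
   - Ozonolysis of the terminal alkene of 6 (O3, CH2Cl2/MeOH, −78 °C, then Me2S; the electron-poor butenolide alkene should react far more slowly) gives [(2R)-3-(hydroxymethyl)-5-oxo-2,5-dihydrofuran-2-yl]acetaldehyde F7.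
   - Heating F6 with F7 in toluene at 80 °C should give 19, since ylides of this type deliver (E)-2-alkyl-2-enals and need no base that could open the butenolide by beta-elimination.

3. Step 7. Process at risk: the hindered enolate may act as a base toward 9 (elimination to allyl iodide), alkylate on oxygen, or a second enolate may displace the remaining iodide; facial selectivity may also erode with the unactivated electrophile. Fallback, setting out from 8 and returning to 10:
   - Alkylation of the enolate of 8 with allyl bromide (LiN(i-Pr)2, THF, −78 to 0 °C), a reactive electrophile for which anti attack is dependable, gives (5S,6S)-2,6-dimethyl-5-(prop-1-en-2-yl)-6-(prop-2-en-1-yl)cyclohex-2-en-1-one F8.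
   - Anti-Markovnikov hydroboration of the monosubstituted alkene with bis(3-methylbutan-2-yl)borane (THF, 0 °C; the isopropenyl group and the hindered ketone should react much more slowly) gives (5S,6S)-6-{3-[bis(3-methylbutan-2-yl)boranyl]propyl}-2,6-dimethyl-5-(prop-1-en-2-yl)cyclohex-2-en-1-one F9, not isolated.
   - Iodinolysis (I2, NaOMe, MeOH, 0 °C) converts its primary B–C bond into the C–I bond of 10.

Further compounds
F1 | step 8 | methyl 2-{[(1S,6S)-1,3-dimethyl-2-oxo-6-(prop-1-en-2-yl)cyclohex-3-en-1-yl]methyl}prop-2-enoate | CC1=CC[C@H]([C@](C)(CC(=C)C(=O)OC)C1=O)C(C)=C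
F2 | step 8 | methyl (4aS,8aS)-4,4,7,8a-tetramethyl-8-oxo-1,2,3,4,4a,5,8,8a-octahydronaphthalene-2-carboxylate (C2 epimers) | CC1=CC[C@H]2C(C)(C)CC(C(=O)OC)C[C@]2(C)C1=O
F3 | step 8 | (4aS,8aS)-4,4,7,8a-tetramethyl-8-oxo-1,2,3,4,4a,5,8,8a-octahydronaphthalene-2-carboxylic acid (C2 epimers) | CC1=CC[C@H]2C(C)(C)CC(C(O)=O)C[C@]2(C)C1=O
F4 | step 12 | 2-bromo-4-[(4aS,8aS)-2,5,5,8a-tetramethyl-3,4,4a,5,6,7,8,8a-octahydronaphthalen-1-yl]butanal (C2 epimers) | CC1=C(CCC(Br)C=O)[C@@]2(C)CCCC(C)(C)[C@@H]2CC1
F5 | step 12 | {1-oxo-4-[(4aS,8aS)-2,5,5,8a-tetramethyl-3,4,4a,5,6,7,8,8a-octahydronaphthalen-1-yl]butan-2-yl}triphenylphosphonium bromide | CC1=C(CCC(C=O)[P+](c3ccccc3)(c3ccccc3)c3ccccc3)[C@@]2(C)CCCC(C)(C)[C@@H]2CC1.[Br-]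
F6 | step 12 | 4-[(4aS,8aS)-2,5,5,8a-tetramethyl-3,4,4a,5,6,7,8,8a-octahydronaphthalen-1-yl]-2-(triphenylphosphoranylidene)butanal | CC1=C(CCC(C=O)=P(c3ccccc3)(c3ccccc3)c3ccccc3)[C@@]2(C)CCCC(C)(C)[C@@H]2CC1
F7 | step 12 | [(2R)-3-(hydroxymethyl)-5-oxo-2,5-dihydrofuran-2-yl]acetaldehyde | O=CC[C@H]1OC(=O)C=C1CO
F8 | step 7 | (5S,6S)-2,6-dimethyl-5-(prop-1-en-2-yl)-6-(prop-2-en-1-yl)cyclohex-2-en-1-one | CC1=CC[C@H]([C@](C)(CC=C)C1=O)C(C)=C
F9 | step 7 | (5S,6S)-6-{3-[bis(3-methylbutan-2-yl)boranyl]propyl}-2,6-dimethyl-5-(prop-1-en-2-yl)cyclohex-2-en-1-one | CC1=CC[C@H]([C@](C)(CCCB(C(C)C(C)C)C(C)C(C)C)C1=O)C(C)=C
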